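**Strategy.** Everything rests on cutting the C7–C8 bond of the carbocycle (C4a, C5, C6, C7, C8, C8a; isochromene numbering). The tertiary α-ketol C8(=O)–C7(OH)(CH3), whose carbonyl sits on the sp2 carbon C8a of the C4a=C8a ring-fusion alkene beside the C6 oxygen stereocentre, is a benzoin retron. One carbene-catalysed crossed aldehyde–ketone benzoin therefore closes the carbocycle, forms the C7 carbinol and delivers the enynone needed later. Its precursor is an open-chain (2E)-2-en-4-ynal in which the formyl group (C8) is held cis to a chain ending in a methyl ketone (C7) with an (S)-configured PMB ether at C6. The aryl ester is added afterwards and the pyran ring is closed last through O2–C3.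

Key step: step 13

Remark: the atoms of all intermediates carry the isochromene numbers of the target (C1H2, O2, C3 with the propenyl group, C4, C4a, C5H2, C6, C7, C8, C8a).
Remark: by the sequence rules the tetrasubstituted alkene of 15 and 20, in which CHO and the C5 chain are cis, is 2E (CHO outranks CH2OSi; iodine or the alkynyl carbon outranks C5); the same geometry is Z in 11 to 13.
Assumption: in the hydrolytic kinetic resolution the (R,R) catalyst is taken to spare the epoxide with the spatial arrangement of 3, by analogy with glycidates and epihalohydrins, where the substituent also outranks the ring CH2; the recovered epoxide is checked before scale-up and the (S,S) catalyst is used if the sense is the opposite.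
Assumption: 1, 4, 9 (as a THF solution), 16 and 22 are bought.

**Route**

Step 1
Reactants: 1 2-methyl-2-vinyl-1,3-dioxolane
Product: 2 rac-2-methyl-2-(oxiran-2-yl)-1,3-dioxolane
Conditions: mCPBA (1.5 eq), Na2HPO4, CH2Cl2, 40 °C
Reagents that add atoms: mCPBA, OOC(=O)c1cccc(Cl)c1
Why: Prilezhaev epoxidation of the only alkene, slow because the allylic ketal makes it electron-poor but without a competing site, the buffer protecting the ketal and the new stereocentre being racemic at this stage.

Step 2
Reactants: 2 rac-2-methyl-2-(oxiran-2-yl)-1,3-dioxolane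
Product: 3 (S)-2-methyl-2-(oxiran-2-yl)-1,3-dioxolane
Conditions: (R,R)-N,N'-bis(3,5-di-tert-butylsalicylidene)-1,2-cyclohexanediaminocobalt acetate (0.5 mol %), H2O (0.55 eq), THF (minimal), 0 → 23 °C; distillation
Reagents that add atoms: none
Why: Hydrolytic kinetic resolution of a terminal epoxide, in which the chiral salen complex of trivalent cobalt should hydrolyse the (R)-epoxide much faster, so that the (S)-epoxide, whose stereocentre becomes C6, is distilled from the diol.

Step 3
Reactants: 3 (S)-2-methyl-2-(oxiran-2-yl)-1,3-dioxolane; 4 tert-butyldimethyl(prop-2-yn-1-yloxy)silane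
Product: 6 (S)-5-(tert-butyldimethylsilyloxy)-1-(2-methyl-1,3-dioxolan-2-yl)pent-3-yn-1-ol, via lithium acetylide 5 (not isolated)
Conditions: 4 (1.4 eq), n-BuLi, THF, −78 °C; BF3·OEt2 (1.4 eq); then 3, −78 °C
Reagents that add atoms: none
Why: BF3-promoted alkynylation of a terminal epoxide (Yamaguchi–Hirao type), an SN2 opening at the unsubstituted carbon that forms C4a–C5 and leaves the C6 stereocentre untouched, the ketal being expected to survive the Lewis acid at −78 °C.

Step 4
Reactants: 6 (S)-5-(tert-butyldimethylsilyloxy)-1-(2-methyl-1,3-dioxolan-2-yl)pent-3-yn-1-ol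
Product: 7 (S)-tert-butyl{[5-(4-methoxybenzyloxy)-5-(2-methyl-1,3-dioxolan-2-yl)pent-2-yn-1-yl]oxy}dimethylsilane
Conditions: NaH, PMBCl, n-Bu4NI (cat.), THF/DMF, 0 → 23 °C
Reagents that add atoms: 4-methoxybenzyl chloride, COc1ccc(CCl)cc1
Why: Williamson etherification of the secondary alkoxide, with silyl ether, ketal and internal alkyne inert to NaH.

Step 5
Reactants: 7 (S)-tert-butyl{[5-(4-methoxybenzyloxy)-5-(2-methyl-1,3-dioxolan-2-yl)pent-2-yn-1-yl]oxy}dimethylsilane
Product: 8 (S)-5-(4-methoxybenzyloxy)-5-(2-methyl-1,3-dioxolan-2-yl)pent-2-yn-1-ol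
Conditions: TBAF, THF, 0 °C
Reagents that add atoms: none
Why: Fluoride cleavage of the only silyl ether frees the propargylic hydroxyl that directs the next step.

Step 6
Reactants: 8 (S)-5-(4-methoxybenzyloxy)-5-(2-methyl-1,3-dioxolan-2-yl)pent-2-yn-1-ol; 9 vinylmagnesium chloride
Product: 11 (2Z,5S)-3-iodo-5-(4-methoxybenzyloxy)-5-(2-methyl-1,3-dioxolan-2-yl)-2-vinylpent-2-en-1-ol, via cyclic alkenylmagnesium alkoxide 10 (not isolated)
Conditions: 9 (4 eq), THF/toluene, 70 °C; then I2, THF, −78 → 0 °C
Reagents that add atoms: iodine, II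
Why: Alkoxide-directed anti-carbomagnesiation of a propargylic alcohol, in which the magnesium alkoxide places the vinyl group on the proximal alkyne carbon (C8a) and magnesium on C4a in a five-membered chelate, and iodinolysis with retention fixes the geometry (iodine cis to CH2OH, vinyl cis to the C5 chain).

Step 7
Reactants: 11 (2Z,5S)-3-iodo-5-(4-methoxybenzyloxy)-5-(2-methyl-1,3-dioxolan-2-yl)-2-vinylpent-2-en-1-ol
Product: 12 tert-butyl{[(2Z,5S)-3-iodo-5-(4-methoxybenzyloxy)-5-(2-methyl-1,3-dioxolan-2-yl)-2-vinylpent-2-en-1-yl]oxy}diphenylsilane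
Conditions: TBDPSCl, imidazole, CH2Cl2, 23 °C
Reagents that add atoms: tert-butyldiphenylsilyl chloride, CC(C)(C)[Si](Cl)(c1ccccc1)c1ccccc1
Why: Silylation of the primary allylic alcohol with a group that survives the acid of step 8 and keeps O2 from attacking the alkyne before the last step.

Step 8
Reactants: 12 tert-butyl{[(2Z,5S)-3-iodo-5-(4-methoxybenzyloxy)-5-(2-methyl-1,3-dioxolan-2-yl)-2-vinylpent-2-en-1-yl]oxy}diphenylsilane
Product: 13 (3S,5Z)-6-[(tert-butyldiphenylsilyloxy)methyl]-5-iodo-3-(4-methoxybenzyloxy)octa-5,7-dien-2-one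
Conditions: p-TsOH·H2O (0.2 eq), acetone/H2O 9:1, 45 °C
Reagents that add atoms: water, O
Why: Acid-catalysed ketal hydrolysis, placed before any aldehyde is present, which the PMB and TBDPS ethers and the iodo diene should tolerate and which is too mild to enolise the α-alkoxy ketone at C6.

Step 9
Reactants: 13 (3S,5Z)-6-[(tert-butyldiphenylsilyloxy)methyl]-5-iodo-3-(4-methoxybenzyloxy)octa-5,7-dien-2-one
Product: 15 (2E,5S)-2-[(tert-butyldiphenylsilyloxy)methyl]-3-iodo-5-(4-methoxybenzyloxy)-6-oxohept-2-enal, via vicinal diol 14 (not isolated)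
Conditions: OsO4 (2 mol %), NaIO4 (4 eq), 2,6-lutidine (2 eq), dioxane/H2O 3:1, 23 °C
Reagents that add atoms: osmium tetroxide, O=[Os](=O)(=O)=O; sodium periodate (terminal oxidant that supplies the oxygen through osmium), [Na+].[O-]I(=O)(=O)=O
Why: Lemieux–Johnson cleavage, in which OsO4 dihydroxylates the monosubstituted terminal alkene in preference to the hindered, electron-poor tetrasubstituted iodoalkene and periodate cleaves the diol to the C8 aldehyde under lutidine buffering.

Step 10
Reactants: 16 (E)-crotonaldehyde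
Product: 17 (3E)-1,1-dibromopenta-1,3-diene
Conditions: CBr4 (2 eq), PPh3 (4 eq), CH2Cl2, 0 °C
Reagents that add atoms: carbon tetrabromide, BrC(Br)(Br)Br
Why: First stage of the Corey–Fuchs homologation (Wittig-type dibromo-olefination), which adds the carbon that becomes C4 and leaves the E-alkene alone.

Step 11
Reactants: 17 (3E)-1,1-dibromopenta-1,3-diene
Product: 19 (E)-pent-3-en-1-yne, via lithium pentenynide 18 (not isolated)
Conditions: n-BuLi (2.1 eq), Et2O, −78 → 0 °C; H2O; used as a dried, titrated Et2O solution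
Reagents that add atoms: none
Why: Second stage of the Corey–Fuchs homologation (bromine–lithium exchange, α-elimination with 1,2-shift, protonation of the acetylide), giving the volatile terminal enyne with the E-alkene intact.

Step 12
Reactants: 15 (2E,5S)-2-[(tert-butyldiphenylsilyloxy)methyl]-3-iodo-5-(4-methoxybenzyloxy)-6-oxohept-2-enal; 19 (E)-pent-3-en-1-yne
Product: 20 (2E,5S)-2-[(tert-butyldiphenylsilyloxy)methyl]-5-(4-methoxybenzyloxy)-6-oxo-3-[(E)-pent-3-en-1-yn-1-yl]hept-2-enal
Conditions: PdCl2(PPh3)2 (5 mol %), CuI (10 mol %), Et3N (3 eq), THF, 0 → 23 °C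
Reagents that add atoms: none
Why: Sonogashira coupling of an activated β-iodo enal, which should run near room temperature with retention of alkene geometry to form C4a–C4, the brief exposure to Et3N being too mild to epimerise C6.

Step 13
Reactants: 20 (2E,5S)-2-[(tert-butyldiphenylsilyloxy)methyl]-5-(4-methoxybenzyloxy)-6-oxo-3-[(E)-pent-3-en-1-yn-1-yl]hept-2-enal
Product: 21 (5S,6S)-2-[(tert-butyldiphenylsilyloxy)methyl]-6-hydroxy-5-(4-methoxybenzyloxy)-6-methyl-3-[(E)-pent-3-en-1-yn-1-yl]cyclohex-2-en-1-one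
Conditions: (5aS,10bR)-2-(pentafluorophenyl)-4,5a,6,10b-tetrahydroindeno[2,1-b][1,2,4]triazolo[4,3-d][1,4]oxazin-2-ium tetrafluoroborate (15 mol %; antipode if mismatched), Et3N (20 mol %), toluene, 23 °C
Reagents that add atoms: none
Why: The carbene released from the triazolium salt adds to the C8 aldehyde, proton transfer gives the Breslow enaminol, its C8 carbon attacks the tethered C7 methyl ketone, and proton transfer with loss of the carbene releases the α-ketol. This is the intramolecular crossed aldehyde–ketone benzoin cyclisation, established for six-membered tertiary α-ketols from aldehydes carrying a 3-oxobutyl-type chain on an sp2 carbon, of which 20 is the vinylogous member. The carbocycle (C8, C8a, C4a, C5, C6, C7) closes 6-exo-trig onto the ketone carbonyl, the 2E alkene holding C8 and the ketone chain on the same side. C7 is set under control of the resident C6 stereocentre: in the chair-like transition state the C6 PMB ether and the C7 methyl group are both pseudo-equatorial, so the new C7 oxygen is pseudo-axial and cis to the C6 oxygen, and the catalyst enantiomer is chosen to reinforce this face. The step needs acyl-anion reactivity at C8 in preference to homoenolate reactivity at C4a or C3, which the fully substituted, hindered C4a, the electron-poor N-C6F5 triazolium and the fast six-membered closure onto an α-alkoxy-activated ketone should secure, and only the aldehyde can form the Breslow intermediate, so no homo-coupling competes. A weak amine base in catalytic amount avoids enolisation at C6 and deprotonation at C5.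

Step 14
Reactants: 22 methyl orsellinate (methyl 2,4-dihydroxy-6-methylbenzoate)
Product: 24 methyl 4-(benzyloxy)-2-methoxy-6-methylbenzoate, via methyl 4-benzyloxy-2-hydroxy-6-methylbenzoate 23 (not isolated)
Conditions: BnBr (1.05 eq), K2CO3, acetone, 56 °C; then MeI (5 eq), 50 °C, sealed
Reagents that add atoms: benzyl bromide, BrCc1ccccc1; iodomethane, CI
Why: Two Williamson O-alkylations in sequence, the free 4-OH reacting first with benzyl bromide because the 2-OH is held in a hydrogen bond to the ester, and the chelated 2-OH then being methylated by excess iodomethane.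

Step 15
Reactants: 24 methyl 4-(benzyloxy)-2-methoxy-6-methylbenzoate
Product: 25 4-(benzyloxy)-2-methoxy-6-methylbenzoic acid
Conditions: KOH, DMSO/H2O 4:1, 90 °C; then 1 M HCl
Reagents that add atoms: potassium hydroxide, [K+].[OH-]
Why: Saponification of a di-ortho-substituted benzoate, which needs forcing hydroxide conditions that both aryl ethers tolerate.

Step 16
Reactants: 25 4-(benzyloxy)-2-methoxy-6-methylbenzoic acid
Product: 26 4-hydroxy-2-methoxy-6-methylbenzoic acid
Conditions: H2 (1 atm), 10% Pd/C, EtOAc/MeOH, 23 °C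
Reagents that add atoms: none
Why: Hydrogenolysis of the benzyl ether under neutral conditions at room temperature, where the electron-rich acid should not decarboxylate.

Step 17
Reactants: 26 4-hydroxy-2-methoxy-6-methylbenzoic acid
Product: 28 4-(tert-butyldimethylsilyloxy)-2-methoxy-6-methylbenzoic acid, via bis-silylated acid 27 (not isolated)
Conditions: TBSCl (2.5 eq), imidazole, DMF, 23 °C; then AcOH/THF/H2O 3:1:1, 23 °C
Reagents that add atoms: tert-butyldimethylsilyl chloride, CC(C)(C)[Si](C)(C)Cl
Why: Silylation of phenol and acid followed by selective hydrolysis of the far more labile silyl ester in dilute acid, which the aryl silyl ether withstands.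

Step 18
Reactants: 21 (5S,6S)-2-[(tert-butyldiphenylsilyloxy)methyl]-6-hydroxy-5-(4-methoxybenzyloxy)-6-methyl-3-[(E)-pent-3-en-1-yn-1-yl]cyclohex-2-en-1-one
Product: 29 (5S,6S)-2-[(tert-butyldiphenylsilyloxy)methyl]-5,6-dihydroxy-6-methyl-3-[(E)-pent-3-en-1-yn-1-yl]cyclohex-2-en-1-one
Conditions: DDQ (1.3 eq), CH2Cl2/pH 7 buffer 10:1, 0 °C
Reagents that add atoms: none
Why: Oxidative PMB cleavage by DDQ through the benzylic oxocarbenium ion, which water in the buffered two-phase medium should hydrolyse before the neighbouring C7-OH traps it, the electron-poor enynone and the silyl ether being inert.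

Step 19
Reactants: 29 (5S,6S)-2-[(tert-butyldiphenylsilyloxy)methyl]-5,6-dihydroxy-6-methyl-3-[(E)-pent-3-en-1-yn-1-yl]cyclohex-2-en-1-one; 28 4-(tert-butyldimethylsilyloxy)-2-methoxy-6-methylbenzoic acid
Product: 31 (1S,2S)-4-[(tert-butyldiphenylsilyloxy)methyl]-2-hydroxy-2-methyl-3-oxo-5-[(E)-pent-3-en-1-yn-1-yl]cyclohex-4-en-1-yl 4-(tert-butyldimethylsilyloxy)-2-methoxy-6-methylbenzoate, via acid chloride 30 (not isolated)
Conditions: 28, 1-chloro-N,N,2-trimethylprop-1-en-1-amine, CH2Cl2, 0 → 23 °C; then 29, Et3N, DMAP, CH2Cl2, 0 → 23 °C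
Reagents that add atoms: none
Why: DMAP-catalysed acylation of the secondary C6-OH by the acid chloride, made under neutral conditions from the α-chloro enamine so that the aryl silyl ether survives, with the tertiary C7-OH too hindered to react and the C6 configuration retained.

Step 20
Reactants: 31 (1S,2S)-4-[(tert-butyldiphenylsilyloxy)methyl]-2-hydroxy-2-methyl-3-oxo-5-[(E)-pent-3-en-1-yn-1-yl]cyclohex-4-en-1-yl 4-(tert-butyldimethylsilyloxy)-2-methoxy-6-methylbenzoate
Product: 32 (1S,2S)-2-hydroxy-4-(hydroxymethyl)-2-methyl-3-oxo-5-[(E)-pent-3-en-1-yn-1-yl]cyclohex-4-en-1-yl 4-hydroxy-2-methoxy-6-methylbenzoate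
Conditions: TBAF/AcOH (1:1, 4 eq), THF, 0 → 23 °C
Reagents that add atoms: none
Why: Buffered fluoride desilylation removes the phenolic TBS and the primary TBDPS groups, the acetic acid keeping the medium non-basic so that the aryl ester should not migrate to C7-OH and the α-ketol should not rearrange.

Step 21
Reactants: 32 (1S,2S)-2-hydroxy-4-(hydroxymethyl)-2-methyl-3-oxo-5-[(E)-pent-3-en-1-yn-1-yl]cyclohex-4-en-1-yl 4-hydroxy-2-methoxy-6-methylbenzoate
Product: 33 Comazaphilone G
Conditions: Ph3PAuNTf2 (5 mol %), CH2Cl2, 0 → 23 °C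
Reagents that add atoms: none
Why: Alkyne hydroalkoxylation catalysed by monovalent gold, as in the 6-endo-dig cycloisomerisation of 2-alkynylbenzyl alcohols to 1H-isochromenes, where the C8 ketone polarises the enyne through C8a=C4a so that C3 (also stabilised by the propenyl group) is the electrophilic end, O2 adds there anti to gold and protodeauration at C4 gives the pyran without touching a stereocentre.

**Compound list**

1 | 2-methyl-2-vinyl-1,3-dioxolane | C=CC1(C)OCCO1 | starting material
2 | rac-2-methyl-2-(oxiran-2-yl)-1,3-dioxolane | CC1(OCCO1)C2CO2 | intermediate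
3 | (S)-2-methyl-2-(oxiran-2-yl)-1,3-dioxolane | CC1(OCCO1)[C@@H]2CO2 | intermediate
4 | tert-butyldimethyl(prop-2-yn-1-yloxy)silane | C#CCO[Si](C)(C)C(C)(C)C | starting material
5 | lithium acetylide of 4 (not isolated) | [Li]C#CCO[Si](C)(C)C(C)(C)C | intermediate
6 | (S)-5-(tert-butyldimethylsilyloxy)-1-(2-methyl-1,3-dioxolan-2-yl)pent-3-yn-1-ol | CC1(OCCO1)[C@@H](O)CC#CCO[Si](C)(C)C(C)(C)C | intermediate
7 | (S)-tert-butyl{[5-(4-methoxybenzyloxy)-5-(2-methyl-1,3-dioxolan-2-yl)pent-2-yn-1-yl]oxy}dimethylsilane | CC1(OCCO1)[C@@H](OCc2ccc(OC)cc2)CC#CCO[Si](C)(C)C(C)(C)C | intermediate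
8 | (S)-5-(4-methoxybenzyloxy)-5-(2-methyl-1,3-dioxolan-2-yl)pent-2-yn-1-ol | CC1(OCCO1)[C@@H](OCc2ccc(OC)cc2)CC#CCO | intermediate
9 | vinylmagnesium chloride | C=C[Mg]Cl | starting material
10 | cyclic alkenylmagnesium alkoxide (five-membered O–Mg–C4a chelate, vinyl on C8a; not isolated) | CC1(OCCO1)[C@@H](OCc2ccc(OC)cc2)CC3=C(C=C)CO[Mg]3 | intermediate
11 | (2Z,5S)-3-iodo-5-(4-methoxybenzyloxy)-5-(2-methyl-1,3-dioxolan-2-yl)-2-vinylpent-2-en-1-ol | CC1(OCCO1)[C@@H](OCc2ccc(OC)cc2)C/C(I)=C(\C=C)CO | intermediate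
12 | tert-butyl{[(2Z,5S)-3-iodo-5-(4-methoxybenzyloxy)-5-(2-methyl-1,3-dioxolan-2-yl)-2-vinylpent-2-en-1-yl]oxy}diphenylsilane | CC1(OCCO1)[C@@H](OCc2ccc(OC)cc2)C/C(I)=C(\C=C)CO[Si](c2ccccc2)(c2ccccc2)C(C)(C)C | intermediate
13 | (3S,5Z)-6-[(tert-butyldiphenylsilyloxy)methyl]-5-iodo-3-(4-methoxybenzyloxy)octa-5,7-dien-2-one | CC(=O)[C@@H](OCc1ccc(OC)cc1)C/C(I)=C(\C=C)CO[Si](c1ccccc1)(c1ccccc1)C(C)(C)C | intermediate
14 | (3S,5E)-6-[(tert-butyldiphenylsilyloxy)methyl]-7,8-dihydroxy-5-iodo-3-(4-methoxybenzyloxy)oct-5-en-2-one (C7 carbinol epimers; not isolated) | CC(=O)[C@@H](OCc1ccc(OC)cc1)C/C(I)=C(\C(O)CO)CO[Si](c1ccccc1)(c1ccccc1)C(C)(C)C | intermediate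
15 | (2E,5S)-2-[(tert-butyldiphenylsilyloxy)methyl]-3-iodo-5-(4-methoxybenzyloxy)-6-oxohept-2-enal | CC(=O)[C@@H](OCc1ccc(OC)cc1)C/C(I)=C(\C=O)CO[Si](c1ccccc1)(c1ccccc1)C(C)(C)C | intermediate
16 | (E)-crotonaldehyde | C/C=C/C=O | starting material
17 | (3E)-1,1-dibromopenta-1,3-diene | C/C=C/C=C(Br)Br | intermediate
18 | lithium (E)-pent-3-en-1-yn-1-ide (not isolated) | C/C=C/C#C[Li] | intermediate
19 | (E)-pent-3-en-1-yne | C/C=C/C#C | intermediate
20 | (2E,5S)-2-[(tert-butyldiphenylsilyloxy)methyl]-5-(4-methoxybenzyloxy)-6-oxo-3-[(E)-pent-3-en-1-yn-1-yl]hept-2-enal | CC(=O)[C@@H](OCc1ccc(OC)cc1)C/C(C#C/C=C/C)=C(\C=O)CO[Si](c1ccccc1)(c1ccccc1)C(C)(C)C | intermediate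
21 | (5S,6S)-2-[(tert-butyldiphenylsilyloxy)methyl]-6-hydroxy-5-(4-methoxybenzyloxy)-6-methyl-3-[(E)-pent-3-en-1-yn-1-yl]cyclohex-2-en-1-one (C6-OPMB and C7-OH cis) | C/C=C/C#CC1=C(CO[Si](c2ccccc2)(c2ccccc2)C(C)(C)C)C(=O)[C@@](C)(O)[C@@H](OCc2ccc(OC)cc2)C1 | intermediate
22 | methyl orsellinate (methyl 2,4-dihydroxy-6-methylbenzoate) | COC(=O)c1c(C)cc(O)cc1O | starting material
23 | methyl 4-(benzyloxy)-2-hydroxy-6-methylbenzoate (not isolated) | COC(=O)c1c(C)cc(OCc2ccccc2)cc1O | intermediate
24 | methyl 4-(benzyloxy)-2-methoxy-6-methylbenzoate | COC(=O)c1c(C)cc(OCc2ccccc2)cc1OC | intermediate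
25 | 4-(benzyloxy)-2-methoxy-6-methylbenzoic acid | COc1cc(OCc2ccccc2)cc(C)c1C(=O)O | intermediate
26 | 4-hydroxy-2-methoxy-6-methylbenzoic acid | COc1cc(O)cc(C)c1C(=O)O | intermediate
27 | tert-butyldimethylsilyl 4-(tert-butyldimethylsilyloxy)-2-methoxy-6-methylbenzoate (not isolated) | COc1cc(O[Si](C)(C)C(C)(C)C)cc(C)c1C(=O)O[Si](C)(C)C(C)(C)C | intermediate
28 | 4-(tert-butyldimethylsilyloxy)-2-methoxy-6-methylbenzoic acid | COc1cc(O[Si](C)(C)C(C)(C)C)cc(C)c1C(=O)O | intermediate
29 | (5S,6S)-2-[(tert-butyldiphenylsilyloxy)methyl]-5,6-dihydroxy-6-methyl-3-[(E)-pent-3-en-1-yn-1-yl]cyclohex-2-en-1-one | C/C=C/C#CC1=C(CO[Si](c2ccccc2)(c2ccccc2)C(C)(C)C)C(=O)[C@@](C)(O)[C@@H](O)C1 | intermediate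
30 | 4-(tert-butyldimethylsilyloxy)-2-methoxy-6-methylbenzoyl chloride (not isolated) | COc1cc(O[Si](C)(C)C(C)(C)C)cc(C)c1C(Cl)=O | intermediate
31 | (1S,2S)-4-[(tert-butyldiphenylsilyloxy)methyl]-2-hydroxy-2-methyl-3-oxo-5-[(E)-pent-3-en-1-yn-1-yl]cyclohex-4-en-1-yl 4-(tert-butyldimethylsilyloxy)-2-methoxy-6-methylbenzoate | C/C=C/C#CC1=C(CO[Si](c2ccccc2)(c2ccccc2)C(C)(C)C)C(=O)[C@@](C)(O)[C@@H](OC(=O)c2c(C)cc(O[Si](C)(C)C(C)(C)C)cc2OC)C1 | intermediate
32 | (1S,2S)-2-hydroxy-4-(hydroxymethyl)-2-methyl-3-oxo-5-[(E)-pent-3-en-1-yn-1-yl]cyclohex-4-en-1-yl 4-hydroxy-2-methoxy-6-methylbenzoate | C/C=C/C#CC1=C(CO)C(=O)[C@@](C)(O)[C@@H](OC(=O)c2c(C)cc(O)cc2OC)C1 | intermediate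
33 | Comazaphilone G, (6S,7S)-7-hydroxy-7-methyl-8-oxo-3-[(E)-prop-1-en-1-yl]-5,6,7,8-tetrahydro-1H-isochromen-6-yl 4-hydroxy-2-methoxy-6-methylbenzoate | C/C=C/C1=CC2=C(CO1)C(=O)[C@@](C)(O)[C@@H](OC(=O)c1c(C)cc(O)cc1OC)C2 | target

**Step count**

Total: 21 steps. Longest linear sequence: 15 steps (1, 2, 3, 4, 5, 6, 7, 8, 9, 12, 13, 18, 19, 20, 21) from 1.

**Steps most likely to fail**

Step 13. The Breslow intermediate of the dienynal may be protonated at C4a or C3 (homoenolate or redox paths) instead of adding to the ketone, or the attack on the ketone may show poor facial selectivity at C7.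

Step 19. The acylation of the secondary C6-OH, flanked by the quaternary C7, with a di-ortho-substituted aroyl chloride may be too slow, so that acyl migration to C7-OH or base-induced decay of the α-ketol takes over. The fallback sets out from 29 and activates the alcohol instead of the acyl donor: Bu2Sn(OMe)2 (toluene, 60 °C, methanol removed) should give the dibutylstannylene acetal F1 of the cis-diol. Its more accessible secondary tin alkoxide reacts with acid chloride 30 under neutral conditions, and aqueous work-up returns to 31.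

Step 21. The oxygen may attack C4 in a 5-exo mode, or the gold catalyst may degrade the polyunsaturated substrate or the acid-sensitive dienol ether as it forms. The fallback sets out from 32 and fixes the regiochemistry by an intermolecular conjugate addition: diethylamine (EtOH, 23 °C) should add 1,6 to the ynenone at C3 to give the dienaminone F2. Mild acid (PPTS or AcOH, CH2Cl2) then lets C1-OH displace the amine at C3 by addition–elimination, which closes the pyran and arrives at 33.

Further compounds
F1 | step 19 | dibutylstannylene acetal (2,2-dibutyl-1,3,2-dioxastannolane) of diol 29 across O6 and O7 | C/C=C/C#CC1=C(CO[Si](c2ccccc2)(c2ccccc2)C(C)(C)C)C(=O)[C@@]3(C)O[Sn](CCCC)(CCCC)O[C@H]3C1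
F2 | step 21 | C3 diethylamino dienone from 1,6-addition of diethylamine to 32 | C/C=C/C(N(CC)CC)=CC1=C(CO)C(=O)[C@@](C)(O)[C@@H](OC(=O)c2c(C)cc(O)cc2OC)C1
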